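**Assumptions**
- Noreugenin (5,7-dihydroxy-2-methylchromone) is treated as a catalogue starting material.
- The sense of induction of the chiral phosphate in Step 4 cannot be predicted with confidence. Whichever TRIP antipode gives (3S,4R) is the one used.

**Retrosynthetic overview**
1. Chrotacumine D ⇒ O-debenzylation and N-Boc→N-Me exchange of a protected cis-3-veratroyloxy-4-(chromon-8-yl)piperidine.
2. Key disconnection (new step): the C3–O ester bond and the C4–H bond come from an enantioselective anti-Markovnikov addition of veratric acid across an 8-(tetrahydropyridin-4-yl)chromone. This installs the ester and both stereocentres at once.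
3. The C8–C4' bond comes from Suzuki coupling of an 8-iodochromone with the commercial N-Boc-tetrahydropyridin-4-yl boronate.
4. The 8-iodochromone comes from noreugenin by O-benzylation and C8 iodination.
5. Ring order: no ring is built de novo. The chromone comes intact from noreugenin, the six-membered N-ring from the boronate (saturated in the key step), and the veratroyl ring from veratric acid.

**Route**

Step 1
Reactants: 1 noreugenin; 2 benzyl bromide
Product: 3, 5,7-bis(benzyloxy)-2-methyl-4H-chromen-4-one
Conditions: BnBr (2.6 equiv), K2CO3, TBAI (cat.), DMF, 70 °C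
Reagents that add atoms: benzyl bromide, BrCc1ccccc1
Why: Williamson O-alkylation of both phenols, with heat and iodide catalysis needed to alkylate the chelated 5-OH; K2CO3 is too weak to touch the 2-methyl group.

Step 2
Reactants: 3; 4 N-iodosuccinimide
Product: 5, 5,7-bis(benzyloxy)-8-iodo-2-methyl-4H-chromen-4-one
Conditions: NIS (1.1 equiv), TFA (0.3 equiv), MeCN/CH2Cl2, 0 °C → rt, dark
Reagents that add atoms: N-iodosuccinimide, O=C1CCC(=O)N1I
Why: Electrophilic aromatic iodination; with both oxygens alkylated, C8 (para to 5-OBn and less hindered than C6 between two OBn groups) is the preferred site in 5,7-dialkoxychromones.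

Step 3
Reactants: 5; 6 tert-butyl 4-(4,4,5,5-tetramethyl-1,3,2-dioxaborolan-2-yl)-3,6-dihydropyridine-1(2H)-carboxylate
Product: 7, tert-butyl 4-[5,7-bis(benzyloxy)-2-methyl-4-oxo-4H-chromen-8-yl]-3,6-dihydropyridine-1(2H)-carboxylate
Conditions: Pd(dppf)Cl2·CH2Cl2 (5 mol %), K3PO4, 1,4-dioxane/H2O 5:1, 85 °C
Reagents that add atoms: boronate 6, CC(C)(C)OC(=O)N1CCC(=CC1)B1OC(C)(C)C(C)(C)O1
Why: Suzuki–Miyaura coupling of an aryl iodide with an alkenyl pinacol boronate; Boc, benzyl ethers and the chromone tolerate mild phosphate base.

Step 4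
Reactants: 7; 8 3,4-dimethoxybenzoic acid (veratric acid, 3 equiv)
Product: 9, tert-butyl (3S,4R)-4-[5,7-bis(benzyloxy)-2-methyl-4-oxo-4H-chromen-8-yl]-3-[(3,4-dimethoxybenzoyl)oxy]piperidine-1-carboxylate (cis)
Conditions: 9-mesityl-3,6-di-tert-butyl-10-phenylacridinium TRIP-phosphate (5 mol %, the antipode that gives the (3S,4R) product; TRIP = 3,3'-bis(2,4,6-triisopropylphenyl)-BINOL phosphate), 2,4,6-triisopropylbenzenethiol (20 mol %), PhCF3/CH2Cl2 3:1, 450 nm LEDs, −20 °C, Ar; ee upgraded by recrystallisation if needed
Reagents that add atoms: 3,4-dimethoxybenzoic acid, COc1ccc(C(=O)O)cc1OC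
Why: Proposed new method: enantioselective intermolecular anti-Markovnikov hydroacyloxylation by chiral-ion-pair photoredox catalysis. The excited acridinium (E*red ≈ +2.0 V) oxidises the electron-rich aryl-alkene of 7 to a radical cation that stays contact-ion-paired with the chiral phosphate in the low-polarity medium. The phosphate, hydrogen-bonded to veratric acid, acts as a chiral general base and delivers the carboxyl oxygen to one face of the less substituted alkene carbon (C3; enantio-determining C–O bond formation, 3S), leaving the tertiary benzylic C4 radical. That radical takes H from the bulky thiol on the face anti to the new pseudo-axial C3 acyloxy group (1,2-induction), so aryl and ester end up cis (4R). Thiyl radical is reduced by the acridinyl radical and the thiolate is reprotonated by the phosphoric acid, closing both cycles. Closest known chemistry: racemic acridinium/thiol anti-Markovnikov hydroacyloxylation of styrenes, and chiral-counteranion-directed photoredox reactions of alkene radical cations.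

Step 5
Reactants: 9; 10 trifluoroacetic acid
Product: 11, (3S,4R)-4-[5,7-bis(benzyloxy)-2-methyl-4-oxo-4H-chromen-8-yl]piperidin-1-ium-3-yl 3,4-dimethoxybenzoate trifluoroacetate (kept as the salt, not free-based)
Conditions: TFA/CH2Cl2 1:4, 0 °C, 1 h; evaporate with toluene
Reagents that add atoms: trifluoroacetic acid (counter-ion only), OC(=O)C(F)(F)F
Why: Acidolytic Boc cleavage; the secondary benzoate, aryl benzyl ethers and chromone survive brief cold TFA, and keeping the amine protonated prevents O→N acyl shift.

Step 6
Reactants: 11; 12 formaldehyde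
Product: 13, (3S,4R)-4-[5,7-bis(benzyloxy)-2-methyl-4-oxo-4H-chromen-8-yl]-1-methylpiperidin-3-yl 3,4-dimethoxybenzoate
Conditions: 37% aq. HCHO (3 equiv), NaBH(OAc)3 (2.5 equiv), NaOAc (1.1 equiv), DCE, 0 °C → rt
Reagents that add atoms: formaldehyde, C=O
Why: Reductive amination (iminium formation, then triacetoxyborohydride reduction), which does not reduce the ester or chromone; with the phenols still benzylated, formaldehyde cannot do a Mannich reaction at C6.

Step 7
Reactants: 13
Product: 14, chrotacumine D, (3S,4R)-4-(5,7-dihydroxy-2-methyl-4-oxo-4H-chromen-8-yl)-1-methylpiperidin-3-yl 3,4-dimethoxybenzoate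
Conditions: H2 (1 atm), 10% Pd/C, AcOH (1 equiv), EtOAc/MeOH 1:1, rt, monitored to completion
Reagents that add atoms: none
Why: Hydrogenolysis of the two aryl benzyl ethers; the chromone C2=C3 (a vinylogous ester), the non-benzylic C3–O ester and the veratroyl methyl ethers are inert at 1 atm, and neither stereocentre is epimerisable.

**Compound list**
1 | noreugenin (5,7-dihydroxy-2-methyl-4H-chromen-4-one) | Cc1cc(=O)c2c(O)cc(O)cc2o1 | starting material
2 | benzyl bromide | BrCc1ccccc1 | starting material
3 | 5,7-bis(benzyloxy)-2-methyl-4H-chromen-4-one | Cc1cc(=O)c2c(OCc3ccccc3)cc(OCc3ccccc3)cc2o1 | intermediate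
4 | N-iodosuccinimide | O=C1CCC(=O)N1I | starting material
5 | 5,7-bis(benzyloxy)-8-iodo-2-methyl-4H-chromen-4-one | Cc1cc(=O)c2c(OCc3ccccc3)cc(OCc3ccccc3)c(I)c2o1 | intermediate
6 | N-Boc-1,2,3,6-tetrahydropyridine-4-boronic acid pinacol ester | CC(C)(C)OC(=O)N1CCC(=CC1)B1OC(C)(C)C(C)(C)O1 | starting material
7 | tert-butyl 4-[5,7-bis(benzyloxy)-2-methyl-4-oxo-4H-chromen-8-yl]-3,6-dihydropyridine-1(2H)-carboxylate | Cc1cc(=O)c2c(OCc3ccccc3)cc(OCc3ccccc3)c(C3=CCN(C(=O)OC(C)(C)C)CC3)c2o1 | intermediate
8 | 3,4-dimethoxybenzoic acid (veratric acid) | COc1ccc(C(=O)O)cc1OC | starting material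
9 | tert-butyl (3S,4R)-4-[5,7-bis(benzyloxy)-2-methyl-4-oxo-4H-chromen-8-yl]-3-[(3,4-dimethoxybenzoyl)oxy]piperidine-1-carboxylate | COc1ccc(C(=O)O[C@@H]2CN(C(=O)OC(C)(C)C)CC[C@@H]2c2c(OCc4ccccc4)cc(OCc4ccccc4)c3c(=O)cc(C)oc23)cc1OC | intermediate
10 | trifluoroacetic acid | OC(=O)C(F)(F)F | starting material
11 | (3S,4R)-4-[5,7-bis(benzyloxy)-2-methyl-4-oxo-4H-chromen-8-yl]piperidin-1-ium-3-yl 3,4-dimethoxybenzoate trifluoroacetate | COc1ccc(C(=O)O[C@@H]2C[NH2+]CC[C@@H]2c2c(OCc4ccccc4)cc(OCc4ccccc4)c3c(=O)cc(C)oc23)cc1OC.[O-]C(=O)C(F)(F)F | intermediate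
12 | formaldehyde | C=O | starting material
13 | (3S,4R)-4-[5,7-bis(benzyloxy)-2-methyl-4-oxo-4H-chromen-8-yl]-1-methylpiperidin-3-yl 3,4-dimethoxybenzoate | COc1ccc(C(=O)O[C@@H]2CN(C)CC[C@@H]2c2c(OCc4ccccc4)cc(OCc4ccccc4)c3c(=O)cc(C)oc23)cc1OC | intermediate
14 | chrotacumine D | COc1ccc(C(=O)O[C@@H]2CN(C)CC[C@@H]2c2c(O)cc(O)c3c(=O)cc(C)oc23)cc1OC | target

**Totals**
Total steps: 7. Longest linear sequence: 7 (from noreugenin; 6 and 8 are purchased).

**Three steps most likely to fail**

1. Step 4 (proposed new method). Risks: low ee from an unassisted racemic background addition, imperfect cis selectivity in the H-atom transfer, and competing oxidation of veratric acid.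
 Fallback (known chemistry, different approach): make the stereocentres before the chromone.
 - Condense 1,3,5-trimethoxybenzene with 1-methyl-4-piperidone (AcOH/HCl).
 - Hydroboration–oxidation to the trans-alcohol, Swern oxidation, hydride reduction to the cis-alcohol, and classical resolution with dibenzoyl-tartaric acid to the (3S,4R)-piperidinol.
 - BF3·OEt2/Ac2O acetylation, Claisen condensation and acid cyclisation to the chromone, then pyridine·HCl demethylation to rohitukine.
 - Exhaustive veratroylation, then selective aminolysis of the phenolic esters to leave the secondary veratrate.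

2. Step 2 (C8 versus C6 iodination, or over-iodination).
 Fallback: put the iodine in before the pyranone ring exists. Iodinate 4',6'-bis(benzyloxy)-2'-hydroxyacetophenone ortho to the free phenol (C3'), then Claisen condensation with EtOAc/NaH and acid cyclodehydration. The phenol oxygen becomes O1, so the iodine ends up at C8 of 5.

3. Steps 5–6 (O→N acyl migration in the N–H intermediate; cis geometry places the axial ester within reach of the ring nitrogen).
 Fallback: avoid any N–H intermediate by carrying N-methyl from the start. Use commercial 1-methyl-1,2,3,6-tetrahydropyridine-4-boronic acid pinacol ester in Step 3 and run Step 4 on the N-protonated (HBF4) salt, which is not oxidised by the photocatalyst. Hydrogenolysis then gives 14 directly; this would require re-optimising Step 4.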